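## The problem

The target is a 3,3′-linked pair of 4-(4-hydroxyphenyl)chroman-2-ones: lactone A (unprimed locants) carries hydroxyl groups on C5–C8, lactone B (primed locants) on C5′ and C7′. Four contiguous stereocentres lie on the chain C4a–C4–C3–C3′–C4′–C4a′, with configuration 3S,4R,3′S,4′S; the substituents on C3/C4 are cis in lactone A and those on C3′/C4′ are trans in lactone B. C3 and C3′ are α to carbonyl groups and C4 and C4′ are diarylmethine carbons, so every centre can epimerise once its lactone exists, and the cis lactone A, presumably the less stable one, would not survive base. Eight free phenols, four of them on one ring that is easily oxidised to quinones, and two aryl lactones that any good nucleophile opens, rule out oxidants, bases and nucleophiles at the end. The two arenes differ in oxygenation, so the two nearly equivalent halves of the chain must be told apart at some stage. The enabling feature is that joining C4a to C4a′ turns the chain into a 3,6-diarylcyclohex-4-ene-1,2-dicarboxylate with cis aryl groups and trans carboxyl groups. This is the endo adduct of an (E,E)-1,4-diarylbutadiene and a fumarate, in which the carboxyl group cis to its neighbouring aryl group becomes the trans lactone B and the other the cis lactone A.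

## Retrosynthesis

**34 from 32.** Both lactone C(acyl)–O bonds and all O-alkyl bonds are cut together. The fully dealkylated seco compound 33 has a pentahydroxyphenyl and a 2,4,6-trihydroxyphenyl ring, each symmetrical about its bond to C4 or C4′, so each carboxyl group can close only one six-membered lactone and no regiochemical question arises. Closing the lactones last and under acid keeps the cis lactone A away from base. The forward step must cleave seven ethers and a tert-butyl ester and then acylate two phenols without disturbing C3.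

**32 from 27 and 30.** Arene A is cut at C4a–C8a and C5–C6 into the siloxyalkyne 27 and the cyclobutenone 30, which is two steps from dimethyl squarate 28 via 29. C4a was an alkene carbon of the cycloadduct, so the arene has to be grown on it rather than attached. A benzannulation places all five oxygens at once and puts C4a between two of them by mechanism, where stepwise oxidation of a simpler arene would need several regiocontrolled events. The forward reaction asks a hindered alkyne to intercept an electron-rich ketene.

**27 from 22.** The ynol ether oxygen, the terminal alkyne carbon and the aldehyde oxidation level are removed in turn (27 from 24, 24 from 23, 23 from 22). This is the shortest way to make a former alkene carbon the oxygen-flanked arene carbon; the price is an α-aryl aldehyde 23 that must be homologated before it enolises, and an acetylide that must be oxidised in the presence of an ester and an amide.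

**22 from 18 and 19.** Arene B is cut in the same way into siloxyalkyne 18 and commercial 3-ethoxycyclobut-2-en-1-one 19; the resorcinol 21 is capped as its dimethyl ether 22. Arene B is built before arene A because its phloroglucinol pattern tolerates the eight steps that follow, whereas the pentaoxygenated ring should appear as late as possible. The capping keeps the ortho hydroxyl from closing lactone B before the last strongly basic step.

**18 from 11.** The same three operations lead back from 18 through alkyne 15 and aldehyde 14 to the hydroxy amide 13. Amide 13 comes from lactone 12 by aminolysis, and 12 is the silyl ether of 11. The N-methoxy-N-methylamide is chosen for C2′ because it forms directly from the lactone, has no readily removed α-proton, and can still acylate a phenol under acid at the end.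

**11 from 8.** The two carbinol carbons of 11 are rejoined as the alkene of cyclohexene 8, and the lactone oxygen returns to the acyl oxazolidinone. In the forward direction the alkene is cleaved with reductive work-up and the alkoxide next to the imide displaces the oxazolidinone, while its counterpart next to the tert-butyl ester stays free. One step therefore removes the auxiliary and differentiates C4a from C4a′, which is why the ester is chosen as tert-butyl.

**8 from 3 and 7.** C3–C4 and C3′–C4′ are cut in a retro-Diels–Alder sense to the diene 3 and the fumaric ester imide 7. No other cut sets all four centres at once, and the relative configuration follows from alkene geometries and the endo rule instead of from matched pairs of reagents. The forward reaction needs the imide endo and one alkene face, supplied by [Cu((R,R)-t-Bu-box)](SbF6)2, where t-Bu-box is 2,2′-(propane-2,2-diyl)bis(4-tert-butyl-4,5-dihydrooxazole).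

**3 from 1 and 2; 7 from 4 and 5.** The central alkene of 3 is cut by a Horner–Wadsworth–Emmons disconnection into aldehyde 1 and phosphonate 2. The imide N–C bond of 7 is cut into mono-tert-butyl fumarate 4 and 2-oxazolidinone 5, joined through the mixed anhydride 6. All four are commercial.

## Roads not taken

**Alternative 1:** The cut runs through lactone A at C3–C4 and O1–C2. It divides the target into a ring A ortho-quinone methide A4, released by Cs2CO3 from sulfone A3, and the acid A2 that already holds the complete trans lactone B. In the forward step A2 is activated with carbonyldiimidazole, a chiral triazolylidene turns it into a carbene-bound enolate, and this adds to the methide carbon of A4 and is then acylated by the phenoxide, giving the per-O-methylated target A1 (an octamethyl ether).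
- Merits: the route is convergent, needs no arene construction, closes lactone A directly, and such annulations usually give the cis-3,4 product, which is what lactone A needs.
- Weak points: A4 is a fully substituted, electron-rich quinone methide with a methoxy group flanking the reacting carbon. The enolate carbon carries a large stereogenic substituent, so the result depends on a match between catalyst and substrate. The aryl lactone in A2 is itself an acylating agent with an acidic C3′–H under carbonate and carbene. A2 needs its own enantioselective synthesis.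
- Comparison: in step count and convergence this road is clearly better. The chosen plan sets against it that all four centres come from one catalytic event whose relative configuration is fixed by geometry and does not rest on a hindered quinone methide, and it pays with a long arene-building sequence.

**Alternative 2:** Only arene A is disconnected, at C4a–C8a and C5–C6, into cyclobutenone 30 and the siloxyalkyne A6, which carries C4, C3 and an acetate stub for C3′. Heating the two gives phenol A5 with the C8a hydroxyl free and the other four oxygens differentiated.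
- Merits: the most difficult arene is made with every oxygen in place, the free hydroxyl is exactly the lactone oxygen, squarate is cheap, and ring B could be bought as a phloroglucinol ether, so only one benzannulation is needed.
- Weak points: this is a ring synthesis, not a stereochemical solution. C3 and C4 must be set before A6 is made, and C3′ and C4′ afterwards by enolate chemistry next to an existing centre, so the C3–C3′ relationship is left to substrate control. The ynolate has to be formed beside two esters, and the cyclobutenone class is untested.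
- Comparison: the chosen route uses the same ring-forming event as its step 17, so it inherits that uncertainty and is no better there; alternative 2 is also shorter. What the chosen plan offers instead is the C3–C3′ bond and all four centres from one reaction.

**Alternative 3:** The cut is the C4′–C4a′ bond of lactone B. The precursor A8 is the 3,5-dimethoxyphenyl ester of the C2′ acid with a benzylic alcohol at C4′ of either configuration. BF3·OEt2 in hexafluoroisopropanol ionises the alcohol to a 4-methoxybenzyl cation, and the ester arene attacks through the position ortho to its oxygen to close the trans lactone A7.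
- Merits: the step is stereoconvergent at C4′, uses the innate nucleophilicity of a commercial arene, should favour the trans lactone, and avoids any arene construction.
- Weak points: only C4′ is set, and A8 must already contain C4, C3 and C3′, which is the real stereochemical problem. The cation sits next to the enolisable C3′–H and can lose a proton to an alkene, or be captured by the C2 ester carbonyl as a five-membered lactone. An aryl ester prefers the conformation that points the arene away from the cation.
- Comparison: from A8 this road would be much shorter than the chosen one. The chosen plan answers what alternative 3 leaves open, namely the origin of the C4–C3–C3′ triad, and avoids a cation beside an epimerisable centre.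

Key step: step 3

Assumption: the facial sense of [Cu(t-Bu-box)](SbF6)2 is taken from the square-planar two-point-binding model of imide complexes of divalent copper; on that model the (R,R)-ligand gives 8, and the (S,S)-ligand would be used instead if the sense proved opposite.

Remark: locants such as C4a or C3′ are those of the two chroman-2-one units of the target throughout; unprimed is the tetrahydroxy half (A), primed the dihydroxy half (B).

## Route

Step 1
Reactants: 1 (E)-4-methoxycinnamaldehyde; 2 diethyl (4-methoxybenzyl)phosphonate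
Product: 3 (1E,3E)-1,4-bis(4-methoxyphenyl)buta-1,3-diene
Conditions: KO-t-Bu, THF, 0 °C to rt
Reagents that add atoms: none
Why: Horner–Wadsworth–Emmons olefination; the benzylic phosphonate anion adds reversibly and eliminates through the anti oxaphosphetane, so the new alkene is E while the E alkene of 1 is carried over, and the sparingly soluble E,E diene should crystallise free of minor isomers.

Step 2
Reactants: 4 mono-tert-butyl fumarate; 5 2-oxazolidinone
Product: 7 tert-butyl (E)-4-oxo-4-(2-oxo-1,3-oxazolidin-3-yl)but-2-enoate, via mixed pivalic anhydride 6 (not isolated)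
Conditions: t-BuCOCl, Et3N, THF, −20 °C; then 5, LiCl, −20 °C to rt
Reagents that add atoms: none
Why: N-acylation of an oxazolidinone by a mixed pivalic anhydride with LiCl and Et3N; attack occurs at the unhindered fumaroyl carbonyl and the E alkene is untouched.

Step 3
Reactants: 3 (1E,3E)-1,4-bis(4-methoxyphenyl)buta-1,3-diene; 7 tert-butyl (E)-4-oxo-4-(2-oxo-1,3-oxazolidin-3-yl)but-2-enoate
Product: 8 tert-butyl (1S,2S,3S,6R)-3,6-bis(4-methoxyphenyl)-2-(2-oxo-1,3-oxazolidine-3-carbonyl)cyclohex-4-ene-1-carboxylate
Conditions: [Cu((R,R)-t-Bu-box)](SbF6)2 (10 mol %), CH2Cl2, 0 °C to rt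
Reagents that add atoms: none
Why: The cationic complex of divalent copper binds both imide carbonyl groups of 7 in a square-planar chelate, which locks the acyl group s-cis and lowers the alkene LUMO; diene 3 then adds in a concerted, asynchronous [4+2] cycloaddition that is suprafacial on both partners. The closest known reactions are the Diels–Alder additions of acryloyl and fumaroyl oxazolidinones to cyclic and 1-substituted acyclic dienes under the same class of bis(oxazoline) catalysts. The six-membered carbocycle is closed by intermolecular cycloaddition, forming C3–C4 and C3′–C4′ together. C3 and C3′ come out trans because the E geometry of the fumarate is retained. The two aryl-bearing carbons C4 and C4′ come out mutually cis because both diene alkenes are E, and cis to the imide on C3′ because the chelated, more activated carbonyl sits endo while the ester is exo. The absolute sense is set by the ligand: the tert-butyl group next to the bound acyl oxygen covers one alkene face, and with the (R,R)-ligand the open face is Cα-si of the imide carbon, which leads to the (1S,2S,3S,6R) adduct. The step therefore needs imide-endo over ester-endo selectivity and one π-face; two-point binding of the imide, which the ester cannot imitate, and the C2-symmetric ligand secure both. The tert-butyl ester is a spectator chosen for step 4.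

Step 4
Reactants: 8 cyclohexene adduct
Product: 11 hydroxy γ-lactone tert-butyl ester (C4a carbinol free; C4a′ oxygen acylated by C2′), via ozonide 9 (not isolated), via diol imide 10 (not isolated)
Conditions: O3, CH2Cl2, −78 °C; then NaBH4, MeOH, −78 to 0 °C
Reagents that add atoms: ozone, O=[O+][O-]
Why: Ozonolysis of the only alkene with reductive work-up; borohydride takes the ozonide straight to the two primary alcohols, so no α-aryl aldehyde is left to enolise. The C4a′ alkoxide then attacks the acyl oxazolidinone in a 5-exo-trig transacylation that expels 5 and gives the trans γ-lactone, while the C4a alkoxide faces only the hindered tert-butyl ester; no stereocentre is touched and the two ends are now different.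

Step 5
Reactants: 11 hydroxy γ-lactone tert-butyl ester
Product: 12 silyl ether of 11
Conditions: t-BuMe2SiCl, imidazole, DMF, rt
Reagents that add atoms: tert-butyl(chloro)dimethylsilane, CC(C)(C)[Si](C)(C)Cl
Why: Silylation of the only free hydroxyl; it masks the C4a carbinol so that the next step releases the C4a′ oxygen alone.

Step 6
Reactants: 12 silyl ether lactone
Product: 13 hydroxy N-methoxy-N-methylamide
Conditions: Me(MeO)NH·HCl, AlMe3, CH2Cl2, 0 °C to rt
Reagents that add atoms: N,O-dimethylhydroxylamine hydrochloride, CNOC.Cl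
Why: Aminolysis of a γ-lactone by the aluminium amide of N,O-dimethylhydroxylamine (Weinreb amide formation from lactones); it frees the C4a′ hydroxymethyl group and leaves C2′ as an amide that tolerates the later bases, and the tert-butyl ester is too hindered to react.

Step 7
Reactants: 13 hydroxy amide
Product: 14 C4a′ aldehyde
Conditions: Dess–Martin periodinane, pyridine, CH2Cl2, 0 °C
Reagents that add atoms: none
Why: Dess–Martin oxidation of a primary alcohol under buffered, non-basic conditions, so the α-aryl aldehyde forms without enolisation and the hydroxy amide has no time to relactonise; the aldehyde is used crude.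

Step 8
Reactants: 14 C4a′ aldehyde
Product: 15 terminal alkyne (C4a′ is the internal alkyne carbon)
Conditions: MeC(O)C(N2)P(O)(OMe)2, K2CO3, MeOH, 0 °C
Reagents that add atoms: dimethyl (1-diazo-2-oxopropyl)phosphonate, COP(=O)(OC)C(=[N+]=[N-])C(C)=O
Why: Seyferth–Gilbert homologation in the Ohira–Bestmann variant: the diazophosphonate anion adds to the aldehyde, loss of phosphate gives a diazoalkene, and 1,2-shift in the alkylidene carbene gives the alkyne; low temperature and a weak base limit enolisation at C4′.

Step 9
Reactants: 15 terminal alkyne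
Product: 18 triisopropylsilyl ynol ether, via lithium acetylide 16 (not isolated), via lithium ynolate 17 (not isolated)
Conditions: LiN(SiMe3)2, THF, −78 °C; LiOO-t-Bu (from t-BuOOH and LiN(SiMe3)2), −78 to 0 °C; then i-Pr3SiOTf, −78 °C
Reagents that add atoms: tert-butyl hydroperoxide, CC(C)(C)OO; triisopropylsilyl trifluoromethanesulfonate, CC(C)[Si](C(C)C)(C(C)C)OS(=O)(=O)C(F)(F)F
Why: Oxidation of a lithium acetylide by lithium tert-butyl peroxide to the ynolate and O-silylation with a bulky silyl triflate, the standard route to 1-siloxyalkynes; the amide base removes the alkyne proton far faster than the hindered tertiary α-protons of the tert-butyl ester and the amide.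

Step 10
Reactants: 18 triisopropylsilyl ynol ether; 19 3-ethoxycyclobut-2-en-1-one
Product: 21 ring B resorcinol with free C4a carbinol, via silylated phenol 20 (not isolated)
Conditions: toluene, 80 °C; then Bu4NF, AcOH, THF, 0 °C to rt
Reagents that add atoms: none
Why: Danheiser benzannulation: electrocyclic ring opening of 19, [2+2] cycloaddition of the resulting ketene with the siloxyalkyne (ketene carbon to the chain-bearing alkyne carbon), ring opening, six-electron electrocyclisation and tautomerisation give a phenol in which C4a′ lies between the two oxygenated carbons and the ethoxy group is para to it. Buffered fluoride then removes the aryl and the primary silyl ether, and the amide stays open in the absence of strong acid.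

Step 11
Reactants: 21 ring B resorcinol
Product: 22 ring B dimethyl ether
Conditions: MeI, K2CO3, DMF, rt
Reagents that add atoms: iodomethane, CI
Why: Williamson methylation of the two phenols with a carbonate base that deprotonates neither the primary alcohol nor the α-positions; capping both ortho hydroxyls keeps the arene inert to the oxidant of step 12 and prevents early closure of lactone B.

Step 12
Reactants: 22 primary alcohol
Product: 23 C4a aldehyde
Conditions: Dess–Martin periodinane, pyridine, CH2Cl2, 0 °C
Reagents that add atoms: none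
Why: Dess–Martin oxidation as in step 7; no free phenol is present and the α-aryl aldehyde is used crude.

Step 13
Reactants: 23 C4a aldehyde
Product: 24 terminal alkyne (C4a is the internal alkyne carbon)
Conditions: MeC(O)C(N2)P(O)(OMe)2, K2CO3, MeOH, 0 °C
Reagents that add atoms: dimethyl (1-diazo-2-oxopropyl)phosphonate, COP(=O)(OC)C(=[N+]=[N-])C(C)=O
Why: Ohira–Bestmann homologation as in step 8, here at the A end.

Step 14
Reactants: 24 terminal alkyne
Product: 27 triisopropylsilyl ynol ether, via lithium acetylide 25 (not isolated), via lithium ynolate 26 (not isolated)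
Conditions: LiN(SiMe3)2, THF, −78 °C; LiOO-t-Bu (from t-BuOOH and LiN(SiMe3)2), −78 to 0 °C; then i-Pr3SiOTf, −78 °C
Reagents that add atoms: tert-butyl hydroperoxide, CC(C)(C)OO; triisopropylsilyl trifluoromethanesulfonate, CC(C)[Si](C(C)C)(C(C)C)OS(=O)(=O)C(F)(F)F
Why: Acetylide oxidation and O-silylation as in step 9; the molecule now holds only ethers, a tert-butyl ester and the amide, none of which competes for the base at −78 °C.

Step 15
Reactants: 28 dimethyl squarate
Product: 29 4-hydroxy-2,3-dimethoxycyclobut-2-en-1-one
Conditions: LiAlH(O-t-Bu)3, THF, −78 °C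
Reagents that add atoms: none
Why: Chemoselective 1,2-reduction of one squarate carbonyl by a bulky, mild aluminium hydride, known for dialkyl squarates; the product is a vinylogous ester and is not reduced further, and its new centre (racemic) is destroyed in step 17.

Step 16
Reactants: 29 4-hydroxy-2,3-dimethoxycyclobut-2-en-1-one
Product: 30 4-(tert-butyldimethylsilyloxy)-2,3-dimethoxycyclobut-2-en-1-one
Conditions: t-BuMe2SiOTf, 2,6-lutidine, CH2Cl2, −78 °C
Reagents that add atoms: tert-butyldimethylsilyl trifluoromethanesulfonate, CC(C)(C)[Si](C)(C)OS(=O)(=O)C(F)(F)F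
Why: O-silylation with a silyl triflate and a hindered pyridine, chosen because nucleophilic amines would displace the vinylogous ester methoxy group; the silyl ether also blocks acid-induced loss of methanol.

Step 17
Reactants: 27 triisopropylsilyl ynol ether; 30 4-(tert-butyldimethylsilyloxy)-2,3-dimethoxycyclobut-2-en-1-one
Product: 32 ring A triol (hydroxyls on C5 and C8 and C8a; methoxy on C6 and C7), via bis-silylated phenol 31 (not isolated)
Conditions: toluene, 80 to 110 °C; then Bu4NF, AcOH, THF, 0 °C
Reagents that add atoms: none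
Why: Proposed new method: a Danheiser-type benzannulation with a 4-silyloxy-2,3-dialkoxycyclobutenone, a partner class not yet shown in the intermolecular reaction with alkynes; thermal four-electron ring opening of 30 (silyloxy group turning outward) gives a ketene whose carbonyl carbon is attacked by the chain-bearing carbon of the siloxyalkyne in a [2+2] cycloaddition, and ring opening, six-electron electrocyclisation and tautomerisation give the hexasubstituted phenol 31 with C4a between C8a–OH and C5–OSi; the closest known reactions are the benzannulation of 3-alkoxycyclobutenones with siloxyalkynes (step 10) and the thermal ring expansion of squarate-derived 4-hydroxycyclobutenones; buffered fluoride then frees the two silylated phenols, and 32 is used at once under argon.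

Step 18
Reactants: 32 ring A triol
Product: 34 target lactone dimer, via dealkylated seco acid 33 (not isolated)
Conditions: BBr3 (excess), CH2Cl2, −78 °C to rt; MeOH; then 2 M HCl, THF, 45 °C, under Ar
Reagents that add atoms: none
Why: Lewis-acid ether cleavage: BBr3 binds each aryl ether oxygen and bromide removes the methyl or ethyl group, and the tert-butyl ester is cleaved as well. In the acidic phase the acid on C3 and the amide on C3′ acylate an ortho hydroxyl of the now symmetrical pentahydroxyphenyl and trihydroxyphenyl rings, each closing only its own six-membered lactone, helped by the substituents on C3 and C4 as in a trimethyl lock. No base is present, so the cis lactone A keeps its configuration.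

## Compound list

1 | (E)-3-(4-methoxyphenyl)prop-2-enal (4-methoxycinnamaldehyde) | COc1ccc(/C=C/C=O)cc1 | starting material
2 | diethyl (4-methoxybenzyl)phosphonate | CCOP(=O)(Cc1ccc(OC)cc1)OCC | starting material
3 | (1E,3E)-1,4-bis(4-methoxyphenyl)buta-1,3-diene | COc1ccc(/C=C/C=C/c2ccc(OC)cc2)cc1 | intermediate
4 | (E)-4-tert-butoxy-4-oxobut-2-enoic acid (mono-tert-butyl fumarate) | CC(C)(C)OC(=O)/C=C/C(=O)O | starting material
5 | 1,3-oxazolidin-2-one | O=C1NCCO1 | starting material
6 | (E)-4-tert-butoxy-4-oxobut-2-enoic 2,2-dimethylpropanoic anhydride (not isolated) | CC(C)(C)OC(=O)/C=C/C(=O)OC(=O)C(C)(C)C | intermediate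
7 | tert-butyl (E)-4-oxo-4-(2-oxo-1,3-oxazolidin-3-yl)but-2-enoate | CC(C)(C)OC(=O)/C=C/C(=O)N1CCOC1=O | intermediate
8 | tert-butyl (1S,2S,3S,6R)-3,6-bis(4-methoxyphenyl)-2-(2-oxo-1,3-oxazolidine-3-carbonyl)cyclohex-4-ene-1-carboxylate | C1=C[C@H](c2ccc(OC)cc2)[C@H](C(=O)N2CCOC2=O)[C@@H](C(=O)OC(C)(C)C)[C@@H]1c1ccc(OC)cc1 | intermediate
9 | ozonide of 8: 1,2,4-trioxolane across the former alkene carbons, other centres as in 8, acetal centres undefined (not isolated) | C12OOC(O1)[C@H](c1ccc(OC)cc1)[C@H](C(=O)N1CCOC1=O)[C@@H](C(=O)OC(C)(C)C)[C@@H]2c1ccc(OC)cc1 | intermediate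
10 | tert-butyl (2S,3R)-4-hydroxy-2-[(2S,3S)-4-hydroxy-3-(4-methoxyphenyl)-1-oxo-1-(2-oxo-1,3-oxazolidin-3-yl)butan-2-yl]-3-(4-methoxyphenyl)butanoate (not isolated) | OC[C@@H](c1ccc(OC)cc1)[C@H](C(=O)OC(C)(C)C)[C@@H](C(=O)N1CCOC1=O)[C@@H](c1ccc(OC)cc1)CO | intermediate
11 | tert-butyl (2S,3R)-4-hydroxy-3-(4-methoxyphenyl)-2-[(3S,4S)-4-(4-methoxyphenyl)-2-oxooxolan-3-yl]butanoate | OC[C@@H](c1ccc(OC)cc1)[C@H](C(=O)OC(C)(C)C)[C@H]1C(=O)OC[C@@H]1c1ccc(OC)cc1 | intermediate
12 | tert-butyl (2S,3R)-4-[tert-butyl(dimethyl)silyl]oxy-3-(4-methoxyphenyl)-2-[(3S,4S)-4-(4-methoxyphenyl)-2-oxooxolan-3-yl]butanoate | CC(C)(C)[Si](C)(C)OC[C@@H](c1ccc(OC)cc1)[C@H](C(=O)OC(C)(C)C)[C@H]1C(=O)OC[C@@H]1c1ccc(OC)cc1 | intermediate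
13 | tert-butyl (2S,3R)-4-[tert-butyl(dimethyl)silyl]oxy-2-[(2S,3S)-4-hydroxy-1-[methoxy(methyl)amino]-3-(4-methoxyphenyl)-1-oxobutan-2-yl]-3-(4-methoxyphenyl)butanoate | CC(C)(C)[Si](C)(C)OC[C@@H](c1ccc(OC)cc1)[C@H](C(=O)OC(C)(C)C)[C@@H](C(=O)N(C)OC)[C@@H](c1ccc(OC)cc1)CO | intermediate
14 | tert-butyl (2S,3R)-4-[tert-butyl(dimethyl)silyl]oxy-2-[(2S,3S)-1-[methoxy(methyl)amino]-3-(4-methoxyphenyl)-1,4-dioxobutan-2-yl]-3-(4-methoxyphenyl)butanoate | CC(C)(C)[Si](C)(C)OC[C@@H](c1ccc(OC)cc1)[C@H](C(=O)OC(C)(C)C)[C@@H](C(=O)N(C)OC)[C@@H](c1ccc(OC)cc1)C=O | intermediate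
15 | tert-butyl (2S,3R)-4-[tert-butyl(dimethyl)silyl]oxy-2-[(2S,3R)-1-[methoxy(methyl)amino]-3-(4-methoxyphenyl)-1-oxopent-4-yn-2-yl]-3-(4-methoxyphenyl)butanoate | CC(C)(C)[Si](C)(C)OC[C@@H](c1ccc(OC)cc1)[C@H](C(=O)OC(C)(C)C)[C@@H](C(=O)N(C)OC)[C@@H](c1ccc(OC)cc1)C#C | intermediate
16 | lithium acetylide of 15 (not isolated) | CC(C)(C)[Si](C)(C)OC[C@@H](c1ccc(OC)cc1)[C@H](C(=O)OC(C)(C)C)[C@@H](C(=O)N(C)OC)[C@@H](c1ccc(OC)cc1)C#[C-].[Li+] | intermediate
17 | lithium ynolate formed from 16 (not isolated) | CC(C)(C)[Si](C)(C)OC[C@@H](c1ccc(OC)cc1)[C@H](C(=O)OC(C)(C)C)[C@@H](C(=O)N(C)OC)[C@@H](c1ccc(OC)cc1)C#C[O-].[Li+] | intermediate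
18 | tert-butyl (2S,3R)-4-[tert-butyl(dimethyl)silyl]oxy-2-[(2S,3S)-1-[methoxy(methyl)amino]-3-(4-methoxyphenyl)-1-oxo-5-[tri(propan-2-yl)silyl]oxypent-4-yn-2-yl]-3-(4-methoxyphenyl)butanoate | CC(C)(C)[Si](C)(C)OC[C@@H](c1ccc(OC)cc1)[C@H](C(=O)OC(C)(C)C)[C@@H](C(=O)N(C)OC)[C@@H](c1ccc(OC)cc1)C#CO[Si](C(C)C)(C(C)C)C(C)C | intermediate
19 | 3-ethoxycyclobut-2-en-1-one | CCOC1=CC(=O)C1 | starting material
20 | tert-butyl (2S,3R)-4-[tert-butyl(dimethyl)silyl]oxy-2-[(2S,3S)-3-[4-ethoxy-2-hydroxy-6-[tri(propan-2-yl)silyl]oxyphenyl]-1-[methoxy(methyl)amino]-3-(4-methoxyphenyl)-1-oxopropan-2-yl]-3-(4-methoxyphenyl)butanoate (not isolated) | CC(C)(C)[Si](C)(C)OC[C@@H](c1ccc(OC)cc1)[C@H](C(=O)OC(C)(C)C)[C@@H](C(=O)N(C)OC)[C@@H](c1ccc(OC)cc1)c1c(O)cc(OCC)cc1O[Si](C(C)C)(C(C)C)C(C)C | intermediate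
21 | tert-butyl (2S,3R)-2-[(2S,3S)-3-(4-ethoxy-2,6-dihydroxyphenyl)-1-[methoxy(methyl)amino]-3-(4-methoxyphenyl)-1-oxopropan-2-yl]-4-hydroxy-3-(4-methoxyphenyl)butanoate | OC[C@@H](c1ccc(OC)cc1)[C@H](C(=O)OC(C)(C)C)[C@@H](C(=O)N(C)OC)[C@@H](c1ccc(OC)cc1)c1c(O)cc(OCC)cc1O | intermediate
22 | tert-butyl (2S,3R)-2-[(2S,3S)-3-(4-ethoxy-2,6-dimethoxyphenyl)-1-[methoxy(methyl)amino]-3-(4-methoxyphenyl)-1-oxopropan-2-yl]-4-hydroxy-3-(4-methoxyphenyl)butanoate | OC[C@@H](c1ccc(OC)cc1)[C@H](C(=O)OC(C)(C)C)[C@@H](C(=O)N(C)OC)[C@@H](c1ccc(OC)cc1)c1c(OC)cc(OCC)cc1OC | intermediate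
23 | tert-butyl (2S,3R)-2-[(2S,3S)-3-(4-ethoxy-2,6-dimethoxyphenyl)-1-[methoxy(methyl)amino]-3-(4-methoxyphenyl)-1-oxopropan-2-yl]-3-(4-methoxyphenyl)-4-oxobutanoate | O=C[C@@H](c1ccc(OC)cc1)[C@H](C(=O)OC(C)(C)C)[C@@H](C(=O)N(C)OC)[C@@H](c1ccc(OC)cc1)c1c(OC)cc(OCC)cc1OC | intermediate
24 | tert-butyl (2S,3S)-2-[(2S,3S)-3-(4-ethoxy-2,6-dimethoxyphenyl)-1-[methoxy(methyl)amino]-3-(4-methoxyphenyl)-1-oxopropan-2-yl]-3-(4-methoxyphenyl)pent-4-ynoate | C#C[C@@H](c1ccc(OC)cc1)[C@H](C(=O)OC(C)(C)C)[C@@H](C(=O)N(C)OC)[C@@H](c1ccc(OC)cc1)c1c(OC)cc(OCC)cc1OC | intermediate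
25 | lithium acetylide of 24 (not isolated) | [Li+].[C-]#C[C@@H](c1ccc(OC)cc1)[C@H](C(=O)OC(C)(C)C)[C@@H](C(=O)N(C)OC)[C@@H](c1ccc(OC)cc1)c1c(OC)cc(OCC)cc1OC | intermediate
26 | lithium ynolate formed from 25 (not isolated) | [Li+].[O-]C#C[C@@H](c1ccc(OC)cc1)[C@H](C(=O)OC(C)(C)C)[C@@H](C(=O)N(C)OC)[C@@H](c1ccc(OC)cc1)c1c(OC)cc(OCC)cc1OC | intermediate
27 | tert-butyl (2S,3R)-2-[(2S,3S)-3-(4-ethoxy-2,6-dimethoxyphenyl)-1-[methoxy(methyl)amino]-3-(4-methoxyphenyl)-1-oxopropan-2-yl]-3-(4-methoxyphenyl)-5-[tri(propan-2-yl)silyl]oxypent-4-ynoate | CC(C)[Si](C(C)C)(C(C)C)OC#C[C@@H](c1ccc(OC)cc1)[C@H](C(=O)OC(C)(C)C)[C@@H](C(=O)N(C)OC)[C@@H](c1ccc(OC)cc1)c1c(OC)cc(OCC)cc1OC | intermediate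
28 | 3,4-dimethoxycyclobut-3-ene-1,2-dione (dimethyl squarate) | COC1=C(OC)C(=O)C1=O | starting material
29 | 4-hydroxy-2,3-dimethoxycyclobut-2-en-1-one (racemic) | COC1=C(OC)C(O)C1=O | intermediate
30 | 4-[tert-butyl(dimethyl)silyl]oxy-2,3-dimethoxycyclobut-2-en-1-one (racemic) | COC1=C(OC)C(O[Si](C)(C)C(C)(C)C)C1=O | intermediate
31 | tert-butyl (2S,3R)-3-[3-[tert-butyl(dimethyl)silyl]oxy-2-hydroxy-4,5-dimethoxy-6-[tri(propan-2-yl)silyl]oxyphenyl]-2-[(2S,3S)-3-(4-ethoxy-2,6-dimethoxyphenyl)-1-[methoxy(methyl)amino]-3-(4-methoxyphenyl)-1-oxopropan-2-yl]-3-(4-methoxyphenyl)propanoate (not isolated) | Oc1c(O[Si](C)(C)C(C)(C)C)c(OC)c(OC)c(O[Si](C(C)C)(C(C)C)C(C)C)c1[C@@H](c1ccc(OC)cc1)[C@H](C(=O)OC(C)(C)C)[C@@H](C(=O)N(C)OC)[C@@H](c1ccc(OC)cc1)c1c(OC)cc(OCC)cc1OC | intermediate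
32 | tert-butyl (2S,3R)-2-[(2S,3S)-3-(4-ethoxy-2,6-dimethoxyphenyl)-1-[methoxy(methyl)amino]-3-(4-methoxyphenyl)-1-oxopropan-2-yl]-3-(4-methoxyphenyl)-3-(2,3,6-trihydroxy-4,5-dimethoxyphenyl)propanoate | Oc1c(O)c(OC)c(OC)c(O)c1[C@@H](c1ccc(OC)cc1)[C@H](C(=O)OC(C)(C)C)[C@@H](C(=O)N(C)OC)[C@@H](c1ccc(OC)cc1)c1c(OC)cc(OCC)cc1OC | intermediate
33 | (2S,3R)-3-(4-hydroxyphenyl)-2-[(2S,3S)-3-(4-hydroxyphenyl)-1-[methoxy(methyl)amino]-1-oxo-3-(2,4,6-trihydroxyphenyl)propan-2-yl]-3-(pentahydroxyphenyl)propanoic acid (not isolated) | Oc1c(O)c(O)c(O)c(O)c1[C@@H](c1ccc(O)cc1)[C@H](C(=O)O)[C@@H](C(=O)N(C)OC)[C@@H](c1ccc(O)cc1)c1c(O)cc(O)cc1O | intermediate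
34 | (3S,4R)-3-[(3S,4S)-5,7-dihydroxy-4-(4-hydroxyphenyl)-2-oxo-3,4-dihydro-2H-chromen-3-yl]-5,6,7,8-tetrahydroxy-4-(4-hydroxyphenyl)-3,4-dihydro-2H-chromen-2-one | O=C1Oc2c(O)c(O)c(O)c(O)c2[C@@H](c2ccc(O)cc2)[C@H]1[C@H]1C(=O)Oc2cc(O)cc(O)c2[C@@H]1c1ccc(O)cc1 | target

## Step count and least certain steps

Total: 18 steps. Longest linear sequence: 15 steps (1, 3–14, 17, 18); step 2 and steps 15–16 are side branches.

**Step 17 (Proposed new method).** The ring-opened ketene from 30 may be consumed by dimerisation, silyl migration or loss of silanol before it is intercepted. The nucleophilic carbon of 27 is shielded by the branched C4 substituent, and a dialkoxyketene is a weaker electrophile than the ketenes normally used. The fallback uses known chemistry, sets out from alkyne 24 and returns at 32. The lithium acetylide 25 is added at −78 °C to one carbonyl of dimethyl squarate 28 to give the 4-alkynyl-4-hydroxy-2,3-dimethoxycyclobutenone F1. Heating in toluene at 110 °C brings about the Moore rearrangement to the 2,3-dimethoxy-1,4-benzoquinone F2, with the chain on C4a and hydrogen on C8a. Nucleophilic epoxidation of that quinone alkene (H2O2, Na2CO3) gives the epoxyquinone F3, mild acid (silica gel or catalytic TsOH) isomerises it to the hydroxyquinone F4, and Na2S2O4 reduces F4 to 32.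

**Step 3 (key step).** The cycloaddition may be slow, because the conjugated diaryl diene populates its s-cis form poorly and meets a β-substituted dienophile. A slow reaction leaves room for one-electron oxidation or oligomerisation of the electron-rich diene by divalent copper, and for loss of endo and facial selectivity at the higher temperature then needed. The fallback uses covalent control, sets out from 4 and 3 and returns at 11. The mixed anhydride 6 acylates (S)-4-benzyl-2-oxazolidinone (LiCl, Et3N) to the chiral imide F5. Et2AlCl (CH2Cl2, −78 to −20 °C) chelates both carbonyl groups, and the diene adds to the face away from the benzyl group, again Cα-si with the imide endo, to give adduct F6. The conditions of step 4 then lead through ozonide F7 and diol imide F8, which lactonises with loss of the auxiliary to 11.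

**Step 4.** Acyl transfer may be misdirected: the C4a alkoxide can attack the imide to give a six-membered lactone or close onto the tert-butyl ester, and borohydride or methoxide can attack the imide. All these nucleophiles coexist in the alkaline medium, and the outcome rests only on the kinetic preference for five-membered ring closure. The fallback sets out from 8 and returns at 11. Me(MeO)NH·HCl and AlMe3 convert the imide into the N-methoxy-N-methylamide F9. Ozonolysis and NaBH4 give, through ozonide F10, the stable diol amide F11. Catalytic pyridinium p-toluenesulfonate in CH2Cl2 then closes the lactone under equilibrating conditions, in which the five-membered lactone 11 is the thermodynamic product and the tert-butyl ester is inert.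

**Step 8 (the same hazard recurs in step 13).** The α-aryl aldehyde may enolise in K2CO3/MeOH before the diazophosphonate adds, which would epimerise C4′ (C4 in step 13); its α-proton is activated by both the aryl and the formyl group. The fallback sets out from 14 and returns at 15. Neutral Ramirez olefination (CBr4, PPh3, Zn) gives the 1,1-dibromoalkene F12. Hydrogenolysis with Bu3SnH and catalytic Pd(PPh3)4 gives the (Z)-bromoalkene F13, and anti-elimination with KO-t-Bu at −78 °C gives 15. For step 13 the same three operations take 23 through dibromoalkene F14 and (Z)-bromoalkene F15 to 24.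

**Step 18.** The pentahydroxy ring may be oxidised by air during aqueous work-up and purification, and acyl transfer from the amide may be slow enough to leave open material that is hard to separate from 34. The fallback sets out from 32 and returns at 34. The crude product of the dealkylation and lactonisation is not purified but acetylated (Ac2O, pyridine, 0 °C) to the octaacetate F16, which is stable to air and chromatography. Acid methanolysis (HCl, MeOH, under Ar) then releases 34.

## Further compounds

F1 | step 17 | 4-hydroxy-2,3-dimethoxy-4-alkynylcyclobut-2-en-1-one from 25 and 28 (carbinol centre undefined) | COC1=C(OC)C(=O)C1(O)C#C[C@@H](c1ccc(OC)cc1)[C@H](C(=O)OC(C)(C)C)[C@@H](C(=O)N(C)OC)[C@@H](c1ccc(OC)cc1)c1c(OC)cc(OCC)cc1OC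
F2 | step 17 | 2,3-dimethoxy-1,4-benzoquinone with the side chain on C4a and hydrogen on C8a | COC1=C(OC)C(=O)C(=CC1=O)[C@@H](c1ccc(OC)cc1)[C@H](C(=O)OC(C)(C)C)[C@@H](C(=O)N(C)OC)[C@@H](c1ccc(OC)cc1)c1c(OC)cc(OCC)cc1OC
F3 | step 17 | C4a,C8a-epoxide of quinone F2 (epoxide centres undefined) | COC1=C(OC)C(=O)C2(OC2C1=O)[C@@H](c1ccc(OC)cc1)[C@H](C(=O)OC(C)(C)C)[C@@H](C(=O)N(C)OC)[C@@H](c1ccc(OC)cc1)c1c(OC)cc(OCC)cc1OC
F4 | step 17 | 8a-hydroxy derivative of quinone F2 | COC1=C(OC)C(=O)C(=C(O)C1=O)[C@@H](c1ccc(OC)cc1)[C@H](C(=O)OC(C)(C)C)[C@@H](C(=O)N(C)OC)[C@@H](c1ccc(OC)cc1)c1c(OC)cc(OCC)cc1OC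
F5 | step 3 | tert-butyl (E)-4-[(4S)-4-benzyl-2-oxo-1,3-oxazolidin-3-yl]-4-oxobut-2-enoate | CC(C)(C)OC(=O)/C=C/C(=O)N1[C@@H](Cc2ccccc2)COC1=O
F6 | step 3 | tert-butyl (1S,2S,3S,6R)-2-[(4S)-4-benzyl-2-oxo-1,3-oxazolidine-3-carbonyl]-3,6-bis(4-methoxyphenyl)cyclohex-4-ene-1-carboxylate | C1=C[C@H](c2ccc(OC)cc2)[C@H](C(=O)N2[C@@H](Cc3ccccc3)COC2=O)[C@@H](C(=O)OC(C)(C)C)[C@@H]1c1ccc(OC)cc1
F7 | step 3 | ozonide of F6 (not isolated; acetal centres undefined) | C12OOC(O1)[C@H](c1ccc(OC)cc1)[C@H](C(=O)N1[C@@H](Cc3ccccc3)COC1=O)[C@@H](C(=O)OC(C)(C)C)[C@@H]2c1ccc(OC)cc1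
F8 | step 3 | diol imide from F7, the (4S)-4-benzyl analogue of 10 (not isolated) | OC[C@@H](c1ccc(OC)cc1)[C@H](C(=O)OC(C)(C)C)[C@@H](C(=O)N1[C@@H](Cc2ccccc2)COC1=O)[C@@H](c1ccc(OC)cc1)CO
F9 | step 4 | tert-butyl (1S,2S,3S,6R)-2-[methoxy(methyl)carbamoyl]-3,6-bis(4-methoxyphenyl)cyclohex-4-ene-1-carboxylate | C1=C[C@H](c2ccc(OC)cc2)[C@H](C(=O)N(C)OC)[C@@H](C(=O)OC(C)(C)C)[C@@H]1c1ccc(OC)cc1
F10 | step 4 | ozonide of F9 (not isolated; acetal centres undefined) | C12OOC(O1)[C@H](c1ccc(OC)cc1)[C@H](C(=O)N(C)OC)[C@@H](C(=O)OC(C)(C)C)[C@@H]2c1ccc(OC)cc1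
F11 | step 4 | tert-butyl (2S,3R)-4-hydroxy-2-[(2S,3S)-4-hydroxy-1-[methoxy(methyl)amino]-3-(4-methoxyphenyl)-1-oxobutan-2-yl]-3-(4-methoxyphenyl)butanoate | OC[C@@H](c1ccc(OC)cc1)[C@H](C(=O)OC(C)(C)C)[C@@H](C(=O)N(C)OC)[C@@H](c1ccc(OC)cc1)CO
F12 | step 8 | 1,1-dibromoalkene from aldehyde 14 | CC(C)(C)[Si](C)(C)OC[C@@H](c1ccc(OC)cc1)[C@H](C(=O)OC(C)(C)C)[C@@H](C(=O)N(C)OC)[C@@H](c1ccc(OC)cc1)C=C(Br)Br
F13 | step 8 | (Z)-bromoalkene from F12 | CC(C)(C)[Si](C)(C)OC[C@@H](c1ccc(OC)cc1)[C@H](C(=O)OC(C)(C)C)[C@@H](C(=O)N(C)OC)[C@@H](c1ccc(OC)cc1)/C=C\Br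
F14 | step 13 | 1,1-dibromoalkene from aldehyde 23 | BrC(Br)=C[C@@H](c1ccc(OC)cc1)[C@H](C(=O)OC(C)(C)C)[C@@H](C(=O)N(C)OC)[C@@H](c1ccc(OC)cc1)c1c(OC)cc(OCC)cc1OC
F15 | step 13 | (Z)-bromoalkene from F14 | Br/C=C\[C@@H](c1ccc(OC)cc1)[C@H](C(=O)OC(C)(C)C)[C@@H](C(=O)N(C)OC)[C@@H](c1ccc(OC)cc1)c1c(OC)cc(OCC)cc1OC
F16 | step 18 | octaacetate of 34 | O=C1Oc2c(OC(C)=O)c(OC(C)=O)c(OC(C)=O)c(OC(C)=O)c2[C@@H](c2ccc(OC(C)=O)cc2)[C@H]1[C@H]1C(=O)Oc2cc(OC(C)=O)cc(OC(C)=O)c2[C@@H]1c1ccc(OC(C)=O)cc1
A1 | alternative 1 | octa-O-methyl ether of 34 | O=C1Oc2c(OC)c(OC)c(OC)c(OC)c2[C@@H](c2ccc(OC)cc2)[C@H]1[C@H]1C(=O)Oc2cc(OC)cc(OC)c2[C@@H]1c1ccc(OC)cc1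
A2 | alternative 1 | 2-[(3R,4S)-5,7-dimethoxy-4-(4-methoxyphenyl)-2-oxo-3,4-dihydro-2H-chromen-3-yl]acetic acid | OC(=O)C[C@H]1C(=O)Oc2cc(OC)cc(OC)c2[C@@H]1c1ccc(OC)cc1
A3 | alternative 1 | 2,3,4,5-tetramethoxy-6-[(4-methoxyphenyl)(4-methylphenylsulfonyl)methyl]phenol (racemic) | Oc1c(OC)c(OC)c(OC)c(OC)c1C(c1ccc(OC)cc1)S(=O)(=O)c1ccc(C)cc1
A4 | alternative 1 | (6E)-2,3,4,5-tetramethoxy-6-[(4-methoxyphenyl)methylidene]cyclohexa-2,4-dien-1-one | O=C1C(OC)=C(OC)C(OC)=C(OC)/C1=C\c1ccc(OC)cc1
A5 | alternative 2 | ring A phenol with free C8a hydroxyl, silyl ethers on C8 and C5, tert-butyl ester on C3 and methyl acetate stub | Oc1c(O[Si](C)(C)C(C)(C)C)c(OC)c(OC)c(O[Si](C(C)C)(C(C)C)C(C)C)c1[C@@H](c1ccc(OC)cc1)[C@H](C(=O)OC(C)(C)C)CC(=O)OC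
A6 | alternative 2 | triisopropylsilyl ynol ether carrying C4, C3 and the acetate stub | CC(C)[Si](C(C)C)(C(C)C)OC#C[C@@H](c1ccc(OC)cc1)[C@H](C(=O)OC(C)(C)C)CC(=O)OC
A7 | alternative 3 | trans lactone B carrying the open pentamethoxyphenyl half with methyl ester on C3 | COc1c(OC)c(OC)c(OC)c(OC)c1[C@@H](c1ccc(OC)cc1)[C@H](C(=O)OC)[C@H]1C(=O)Oc2cc(OC)cc(OC)c2[C@@H]1c1ccc(OC)cc1
A8 | alternative 3 | 3,5-dimethoxyphenyl ester of the C2′ acid with a C4′ benzylic alcohol (C4′ undefined) | COc1c(OC)c(OC)c(OC)c(OC)c1[C@@H](c1ccc(OC)cc1)[C@H](C(=O)OC)[C@@H](C(=O)Oc1cc(OC)cc(OC)c1)C(O)c1ccc(OC)cc1
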